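The pyranone ring (ring C) is disconnected into an open-chain 2'-fluorodeoxybenzoin and formaldehyde. The C4 ketone is the feature exploited: it acidifies C3 and, being ortho to C8a of ring A, activates that carbon for SNAr. In one pot a base-mediated hydroxymethylation forges C2–C3 and the new C2 alkoxide displaces fluoride at C8a (O1–C8a), delivering the isoflavanone at its final oxidation level. The precursor, an aryl benzyl ketone carrying the fluoro ring A and the chromene ring B, comes from a Pd(OAc)2/XPhos-catalysed ketone α-arylation. The base-labile C3 stereocentre is then fixed by transfer hydrogenation with RuCl[(S,S)-TsDPEN](p-cymene) under dynamic kinetic resolution, re-oxidation and non-basic MOM removal.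

Key step: step 8

Remark: chroman-4-one numbering is used (O1, C2, C3, C4, C4a, C5–C8, C8a; ring A = benzo ring, ring C = pyranone, ring B = the chromene-bearing aryl group); by CIP analysis the single stereocentre C3 of the target is S.
Remark: formaldehyde is used as paraformaldehyde; 5-fluororesorcinol, catechol and 3-chloro-3-methylbut-1-yne are taken as commercial.

Step 1
Reactants: 1 5-fluorobenzene-1,3-diol (5-fluororesorcinol)
Product: 2 1-(2-fluoro-4,6-dihydroxyphenyl)ethan-1-one
Conditions: AcOH, BF3·OEt2, 90 °C; then aq. NaOAc
Reagents that add atoms: acetic acid CC(=O)O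
Why: Friedel–Crafts (Nencki-type) C-acylation should occur at C4 of the resorcinol (para to one hydroxyl, ortho to the other) rather than at the doubly flanked C2, and the BF2 chelate of the resulting o-hydroxy ketone prevents a second acylation.

Step 2
Reactants: 2 1-(2-fluoro-4,6-dihydroxyphenyl)ethan-1-one
Product: 4 1-[2-fluoro-6-methoxy-4-(methoxymethoxy)phenyl]ethan-1-one, via mono-MOM ether 3 (not isolated)
Conditions: MOMCl (1.05 equiv), K2CO3, acetone, 0 °C to rt; then MeI (excess), 50 °C
Reagents that add atoms: chloromethyl methyl ether COCCl; iodomethane CI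
Why: Sequential Williamson etherification should be selective because the para 4-OH is free while the 6-OH is locked in a hydrogen bond to the ketone, so MOMCl takes only the para hydroxyl at low temperature and the chelated phenol is methylated afterwards under forcing conditions.

Step 3
Reactants: 5 benzene-1,2-diol (catechol)
Product: 6 2-(methoxymethoxy)phenol
Conditions: MOMCl (1.0 equiv), K2CO3 (1.0 equiv), acetone, 0 °C to rt
Reagents that add atoms: chloromethyl methyl ether COCCl
Why: Williamson mono-etherification of the symmetrical diol with one equivalent of electrophile should give mainly the mono-acetal, the bis-ether and unreacted catechol being removed by base extraction and chromatography.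

Step 4
Reactants: 6 2-(methoxymethoxy)phenol
Product: 7 4-bromo-2-(methoxymethoxy)phenol
Conditions: NBS, MeCN, −20 to 0 °C
Reagents that add atoms: N-bromosuccinimide O=C1CCC(=O)N1Br
Why: Electrophilic aromatic bromination is directed para to the free phenol, the strongest activating group (as in the bromination of guaiacol), and the neutral bromine source spares the acetal.

Step 5
Reactants: 7 4-bromo-2-(methoxymethoxy)phenol
Product: 8 4-bromo-2-(methoxymethoxy)-1-[(2-methylbut-3-yn-2-yl)oxy]benzene
Conditions: 3-chloro-3-methylbut-1-yne, K2CO3, KI (cat.), CuI (cat.), acetone, reflux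
Reagents that add atoms: 3-chloro-3-methylbut-1-yne CC(C)(Cl)C#C
Why: CuI-assisted O-alkylation of the phenoxide with the tertiary propargylic chloride is the standard entry to aryl 1,1-dimethylpropargyl ethers.

Step 6
Reactants: 8 4-bromo-2-(methoxymethoxy)-1-[(2-methylbut-3-yn-2-yl)oxy]benzene
Product: 9 6-bromo-8-(methoxymethoxy)-2,2-dimethyl-2H-chromene
Conditions: PhNEt2, 185 °C
Reagents that add atoms: none
Why: Thermal aromatic propargyl Claisen rearrangement to the only free ortho position (the other carries OMOM), followed by enolisation, 1,5-hydrogen shift and oxa-6π electrocyclisation, should give the 2,2-dimethyl-2H-chromene with bromine para to the ring oxygen.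

Step 7
Reactants: 4 1-[2-fluoro-6-methoxy-4-(methoxymethoxy)phenyl]ethan-1-one; 9 6-bromo-8-(methoxymethoxy)-2,2-dimethyl-2H-chromene
Product: 10 1-[2-fluoro-6-methoxy-4-(methoxymethoxy)phenyl]-2-[8-(methoxymethoxy)-2,2-dimethyl-2H-chromen-6-yl]ethan-1-one
Conditions: Pd(OAc)2 (2 mol %), XPhos (4 mol %), K3PO4, toluene, 90 °C
Reagents that add atoms: none
Why: Buchwald–Hartwig-type α-arylation of the methyl ketone enolate should stop at mono-arylation because the more acidic deoxybenzoin rests as its hindered enolate, while the C–F bond is inert to zerovalent palladium and the mild phosphate base does not attack the fluoroarene.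

Step 8
Reactants: 10 1-[2-fluoro-6-methoxy-4-(methoxymethoxy)phenyl]-2-[8-(methoxymethoxy)-2,2-dimethyl-2H-chromen-6-yl]ethan-1-one
Product: 12 rac-5-methoxy-7-(methoxymethoxy)-3-[8-(methoxymethoxy)-2,2-dimethyl-2H-chromen-6-yl]chroman-4-one, via aldol adduct 11 (not isolated)
Conditions: (CH2O)n (1.3 equiv), Cs2CO3 (2.5 equiv), DMF, 25 °C then 80 °C
Reagents that add atoms: formaldehyde (as paraformaldehyde) C=O
Why: Cs2CO3 generates the aryl-stabilised enolate of 10, which adds to formaldehyde (aldol hydroxymethylation, C2–C3 bond) to give alkoxide 11; this alkoxide attacks the fluorine-bearing ring-A carbon ortho to the ketone through a Meisenheimer intermediate whose charge is delocalised into the C4 carbonyl, and loss of fluoride forms the O1–C8a bond. The closest known reaction types are the formaldehyde aldol of deoxybenzoins used in classical isoflavanone syntheses and the addition/SNAr annulation of o-fluoroaryl ketones (the oxygen counterpart of the enaminone SNAr cyclisation to 4-quinolones). Ring C closes by a 6-exo addition–elimination at an sp2 carbon, made irreversible by expulsion of fluoride. C3 is formed as a racemate and is deliberately left uncontrolled because it epimerises under the basic conditions; its configuration is set in step 9. The step needs cyclisation to prevail over E1cB dehydration to the α-methylene ketone, Michael dimerisation and a second hydroxymethylation: adventitious water can re-add to any enone and return it to 11, a 3-hydroxymethyl over-adduct can revert by retro-aldol on heating, fluoride is the only leaving group ortho to the activating carbonyl, and the MOM ethers keep both phenols from ionising and quenching the electrophilicity of ring A.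

Step 9
Reactants: 12 rac-5-methoxy-7-(methoxymethoxy)-3-[8-(methoxymethoxy)-2,2-dimethyl-2H-chromen-6-yl]chroman-4-one
Product: 13 (3S,4S)-5-methoxy-7-(methoxymethoxy)-3-[8-(methoxymethoxy)-2,2-dimethyl-2H-chromen-6-yl]chroman-4-ol (cis)
Conditions: RuCl[(S,S)-TsDPEN](p-cymene) (5 mol %), HCO2H/Et3N (1:1), EtOAc, 40 °C
Reagents that add atoms: none
Why: Noyori–Ikariya asymmetric transfer hydrogenation with dynamic kinetic resolution: Et3N should racemise the acidic C3 centre of 12 faster than reduction, and the (S,S)-catalyst should reduce only the (3S)-ketone, delivering hydride anti to the C3 aryl group so that C3 is fixed as S and C4 as S (cis), while the chromene alkene is left untouched.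

Step 10
Reactants: 13 (3S,4S)-5-methoxy-7-(methoxymethoxy)-3-[8-(methoxymethoxy)-2,2-dimethyl-2H-chromen-6-yl]chroman-4-ol
Product: 14 (3S)-5-methoxy-7-(methoxymethoxy)-3-[8-(methoxymethoxy)-2,2-dimethyl-2H-chromen-6-yl]chroman-4-one
Conditions: Dess–Martin periodinane, CH2Cl2, 0 °C to rt
Reagents that add atoms: none
Why: Dess–Martin oxidation of the benzylic secondary alcohol runs without base (acetic acid is the only by-product), so the C3 stereocentre, α-acidic again once the ketone is formed, should not be enolised, and the C4 stereocentre is removed as planned.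

Step 11
Reactants: 14 (3S)-5-methoxy-7-(methoxymethoxy)-3-[8-(methoxymethoxy)-2,2-dimethyl-2H-chromen-6-yl]chroman-4-one
Product: 15 (3S)-7-hydroxy-3-(8-hydroxy-2,2-dimethyl-2H-chromen-6-yl)-5-methoxychroman-4-one (CNP0113665.1)
Conditions: ZnBr2, n-PrSH, CH2Cl2, 0 °C, 10 min
Reagents that add atoms: none
Why: Lewis acid-assisted thiolytic cleavage of the two aryl methoxymethyl acetals (ZnBr2 activates the acetal, propanethiol traps the methoxymethyl cation) is fast at 0 °C and avoids both base and strong protic acid, so the C3 stereocentre, the 5-methyl ether and the chromene should survive.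

Compound list
1 | 5-fluorobenzene-1,3-diol (5-fluororesorcinol) | Oc1cc(O)cc(F)c1 | starting material
2 | 1-(2-fluoro-4,6-dihydroxyphenyl)ethan-1-one | CC(=O)c1c(O)cc(O)cc1F | intermediate
3 | 1-[2-fluoro-6-hydroxy-4-(methoxymethoxy)phenyl]ethan-1-one | CC(=O)c1c(O)cc(OCOC)cc1F | intermediate
4 | 1-[2-fluoro-6-methoxy-4-(methoxymethoxy)phenyl]ethan-1-one | CC(=O)c1c(OC)cc(OCOC)cc1F | intermediate
5 | benzene-1,2-diol (catechol) | Oc1ccccc1O | starting material
6 | 2-(methoxymethoxy)phenol | COCOc1ccccc1O | intermediate
7 | 4-bromo-2-(methoxymethoxy)phenol | COCOc1cc(Br)ccc1O | intermediate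
8 | 4-bromo-2-(methoxymethoxy)-1-[(2-methylbut-3-yn-2-yl)oxy]benzene | COCOc1cc(Br)ccc1OC(C)(C)C#C | intermediate
9 | 6-bromo-8-(methoxymethoxy)-2,2-dimethyl-2H-chromene | COCOc1cc(Br)cc2C=CC(C)(C)Oc12 | intermediate
10 | 1-[2-fluoro-6-methoxy-4-(methoxymethoxy)phenyl]-2-[8-(methoxymethoxy)-2,2-dimethyl-2H-chromen-6-yl]ethan-1-one | COCOc1cc(F)c(C(=O)Cc2cc(OCOC)c3OC(C)(C)C=Cc3c2)c(OC)c1 | intermediate
11 | rac-1-[2-fluoro-6-methoxy-4-(methoxymethoxy)phenyl]-3-hydroxy-2-[8-(methoxymethoxy)-2,2-dimethyl-2H-chromen-6-yl]propan-1-one (aldol adduct) | COCOc1cc(F)c(C(=O)C(CO)c2cc(OCOC)c3OC(C)(C)C=Cc3c2)c(OC)c1 | intermediate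
12 | rac-5-methoxy-7-(methoxymethoxy)-3-[8-(methoxymethoxy)-2,2-dimethyl-2H-chromen-6-yl]chroman-4-one | COc1cc(OCOC)cc2c1C(=O)C(c1cc(OCOC)c3c(c1)C=CC(C)(C)O3)CO2 | intermediate
13 | (3S,4S)-5-methoxy-7-(methoxymethoxy)-3-[8-(methoxymethoxy)-2,2-dimethyl-2H-chromen-6-yl]chroman-4-ol | COc1cc(OCOC)cc2c1[C@@H](O)[C@@H](c1cc(OCOC)c3c(c1)C=CC(C)(C)O3)CO2 | intermediate
14 | (3S)-5-methoxy-7-(methoxymethoxy)-3-[8-(methoxymethoxy)-2,2-dimethyl-2H-chromen-6-yl]chroman-4-one | COc1cc(OCOC)cc2c1C(=O)[C@@H](c1cc(OCOC)c3c(c1)C=CC(C)(C)O3)CO2 | intermediate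
15 | (3S)-7-hydroxy-3-(8-hydroxy-2,2-dimethyl-2H-chromen-6-yl)-5-methoxychroman-4-one | COc1cc(O)cc2c1C(=O)[C@@H](c1cc(O)c3c(c1)C=CC(C)(C)O3)CO2 | target

Total step count: 11 steps.
Longest linear sequence: 9 steps (catechol 5 to target 15, steps 3–11); the ring-A branch (steps 1–2) joins at step 7.

Steps most likely to fail

Step 8. The aldol adduct may lose water by E1cB elimination before SNAr closure, and the resulting α-methylene ketone may be intercepted by a second enolate (Michael dimerisation); the product may also be hydroxymethylated again at C3. The fallback changes the one-carbon unit to the formate oxidation level, where dehydration is impossible. It sets out from 10: Claisen C-formylation with ethyl formate and NaH in THF, followed in the same flask by SNAr O-cyclisation of the β-keto aldehyde enolate onto the C–F carbon, should give the isoflavone 5-methoxy-7-(methoxymethoxy)-3-[8-(methoxymethoxy)-2,2-dimethyl-2H-chromen-6-yl]-4H-chromen-4-one F1. Submitting this isoflavone to the transfer-hydrogenation conditions of step 9 (conjugate reduction to the isoflavanone, then ketone reduction under dynamic kinetic resolution) should bring the route back at 13.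

Step 9. Hydride transfer to the hindered, electron-rich 5-methoxy ketone may be slower than catalyst decay, or racemisation of the substrate may not keep pace with reduction, so that conversion stalls or enantio- and diastereoselectivity erode. The fallback replaces reduction/re-oxidation by an enantioselective protonation. It sets out from 12: kinetic enolisation and silylation (LiN(SiMe3)2, TMSCl, THF, −78 °C) should give the silyl enol ether 5-methoxy-7-(methoxymethoxy)-3-[8-(methoxymethoxy)-2,2-dimethyl-2H-chromen-6-yl]-4-(trimethylsilyloxy)-2H-chromene F2. Protonation of this enol ether with a chiral BINOL-derived N-triflyl thiophosphoramide Brønsted acid catalyst and phenol as the stoichiometric proton source (toluene, rt, catalyst antipode chosen to deliver the S product) should give the (S)-ketone directly, coming back to the route at 14 and bypassing step 10.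

Step 11. Lewis acid-promoted enolisation may erode the C3 configuration, or acid and thiol may add across the chromene double bond, during acetal cleavage. The fallback exchanges the protecting groups before the stereocentre is set. It sets out from 12, where loss of configuration is irrelevant: HCl in MeOH at 40 °C should remove both MOM groups to give the racemic diphenol rac-7-hydroxy-3-(8-hydroxy-2,2-dimethyl-2H-chromen-6-yl)-5-methoxychroman-4-one F3. TBSCl and imidazole in DMF should then give the bis-silyl ether rac-7-(tert-butyldimethylsilyloxy)-3-[8-(tert-butyldimethylsilyloxy)-2,2-dimethyl-2H-chromen-6-yl]-5-methoxychroman-4-one F4. The conditions of step 9 should give the cis-alcohol (3S,4S)-7-(tert-butyldimethylsilyloxy)-3-[8-(tert-butyldimethylsilyloxy)-2,2-dimethyl-2H-chromen-6-yl]-5-methoxychroman-4-ol F5, and Dess–Martin oxidation should give the ketone (3S)-7-(tert-butyldimethylsilyloxy)-3-[8-(tert-butyldimethylsilyloxy)-2,2-dimethyl-2H-chromen-6-yl]-5-methoxychroman-4-one F6. Desilylation of this ketone with HF·pyridine in THF at 0 °C (non-basic fluoride) should come back to the route at 15.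

Further compounds
F1 | step 8 | 5-methoxy-7-(methoxymethoxy)-3-[8-(methoxymethoxy)-2,2-dimethyl-2H-chromen-6-yl]-4H-chromen-4-one | COc1cc(OCOC)cc2c1C(=O)C(c1cc(OCOC)c3c(c1)C=CC(C)(C)O3)=CO2
F2 | step 9 | 5-methoxy-7-(methoxymethoxy)-3-[8-(methoxymethoxy)-2,2-dimethyl-2H-chromen-6-yl]-4-(trimethylsilyloxy)-2H-chromene | COc1cc(OCOC)cc2c1C(O[Si](C)(C)C)=C(c1cc(OCOC)c3c(c1)C=CC(C)(C)O3)CO2
F3 | step 11 | rac-7-hydroxy-3-(8-hydroxy-2,2-dimethyl-2H-chromen-6-yl)-5-methoxychroman-4-one | COc1cc(O)cc2c1C(=O)C(c1cc(O)c3c(c1)C=CC(C)(C)O3)CO2
F4 | step 11 | rac-7-(tert-butyldimethylsilyloxy)-3-[8-(tert-butyldimethylsilyloxy)-2,2-dimethyl-2H-chromen-6-yl]-5-methoxychroman-4-one | COc1cc(O[Si](C)(C)C(C)(C)C)cc2c1C(=O)C(c1cc(O[Si](C)(C)C(C)(C)C)c3c(c1)C=CC(C)(C)O3)CO2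
F5 | step 11 | (3S,4S)-7-(tert-butyldimethylsilyloxy)-3-[8-(tert-butyldimethylsilyloxy)-2,2-dimethyl-2H-chromen-6-yl]-5-methoxychroman-4-ol | COc1cc(O[Si](C)(C)C(C)(C)C)cc2c1[C@@H](O)[C@@H](c1cc(O[Si](C)(C)C(C)(C)C)c3c(c1)C=CC(C)(C)O3)CO2
F6 | step 11 | (3S)-7-(tert-butyldimethylsilyloxy)-3-[8-(tert-butyldimethylsilyloxy)-2,2-dimethyl-2H-chromen-6-yl]-5-methoxychroman-4-one | COc1cc(O[Si](C)(C)C(C)(C)C)cc2c1C(=O)[C@@H](c1cc(O[Si](C)(C)C(C)(C)C)c3c(c1)C=CC(C)(C)O3)CO2
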